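**Retrosynthetic overview**

- The central ketone is traced back to a 1,3-diarylpropyne. The ring A methyl ester delivers water to the alkyne carbon remote from ring A (6-endo participation), so the ester fixes the ketone position.
- The alkyne and the ester are both put on ring A in one palladium/norbornene (Catellani) reaction of the MOM ether of 2-iodo-5-methylphenol: CO2Me goes to the free ortho C–H (C1) and the ring B propargyl arene to the iodine-bearing carbon (C2).
- Feature used: ring A carries three adjacent substituents, C1–CO2Me, C2–CH2 side chain and C3–O. The two carbon groups are ortho to each other and the C3 oxygen fills the second ortho position of C2, so one aryl iodide with one blocking group can take up both.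
- The ring B alkyne comes from 1,3-dimethoxybenzene: C2 chlorination, C5 borylation/oxidation to the symmetric 4-chloro-3,5-dimethoxyphenol, O-allylation/Claisen rearrangement, MOM protection, oxidative cleavage and Ohira–Bestmann homologation.
- No ring is formed: both benzene rings are bought, the target has no stereocentre, and the two MOM ethers are removed last.

Key step: step 10

Remark on the chemistry: the target is achiral and is taken in the open-chain keto form drawn; methyl 3-hydroxy-5-methylbenzoate (used only in a fallback) is assumed to be purchasable.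

**Route**

Step 1
Reactants: 1 2-iodo-5-methylphenol
Product: 2 1-iodo-2-(methoxymethoxy)-4-methylbenzene
Conditions: NaH, MOMCl, THF/DMF, 0 °C to rt
Reagents that add atoms: chloromethyl methyl ether (MOMCl), COCCl
Why: Williamson-type O-alkylation of the sodium phenoxide by the reactive α-chloro ether should give the MOM ether, and the aryl iodide is inert to these conditions.

Step 2
Reactants: 3 2,4,6-trimethylbenzoic acid; 4 methyl chloroformate
Product: 5 methyl 2,4,6-trimethylbenzoyl carbonate
Conditions: Et3N, THF, −10 to 0 °C; filtered, concentrated cold, used fresh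
Reagents that add atoms: none
Why: Acylation of the triethylammonium carboxylate by the chloroformate (mixed carboxylic–carbonic anhydride formation) should be clean, and the two ortho methyl groups shield the aroyl carbonyl and slow disproportionation.

Step 3
Reactants: 6 1,3-dimethoxybenzene
Product: 8 2-chloro-1,3-dimethoxybenzene, via (2,6-dimethoxyphenyl)lithium 7 (not isolated)
Conditions: n-BuLi, THF, 0 °C to rt; then C2Cl6, −78 °C to rt
Reagents that add atoms: hexachloroethane, ClC(Cl)(Cl)C(Cl)(Cl)Cl; n-butyllithium, [Li]CCCC (lithium of 7 only)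
Why: Directed ortho-lithiation takes the C2–H flanked by both methoxy groups, and the aryllithium is chlorinated by chlorine transfer from hexachloroethane.

Step 4
Reactants: 8 2-chloro-1,3-dimethoxybenzene
Product: 10 4-chloro-3,5-dimethoxyphenol, via aryl pinacol boronate 9 (not isolated)
Conditions: [Ir(OMe)(cod)]2 (1.5 mol%), 4,4′-di-tert-butyl-2,2′-bipyridine (3 mol%), B2pin2 (0.6 equiv), THF, 80 °C; then Oxone (2KHSO5·KHSO4·K2SO4), acetone/H2O, rt
Reagents that add atoms: bis(pinacolato)diboron, CC1(C)OB(OC1(C)C)B1OC(C)(C)C(C)(C)O1 (boron of 9 only); potassium peroxymonosulfate, [K+].[O-]S(=O)(=O)OO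
Why: Iridium-catalysed C–H borylation is sterically controlled and should take the only C–H without an ortho substituent (C5, para to chlorine), and peroxide oxidation of the C–B bond with 1,2-aryl shift gives the phenol in the same flask.

Step 5
Reactants: 10 4-chloro-3,5-dimethoxyphenol; 11 allyl bromide
Product: 12 2-chloro-1,3-dimethoxy-5-(prop-2-en-1-yloxy)benzene
Conditions: K2CO3, acetone, reflux
Reagents that add atoms: none
Why: Williamson ether synthesis (SN2 of the phenoxide on the allylic bromide) should give the O-allyl ether.

Step 6
Reactants: 12 2-chloro-1,3-dimethoxy-5-(prop-2-en-1-yloxy)benzene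
Product: 14 2-allyl-4-chloro-3,5-dimethoxyphenol, via ortho-dienone 13 (not isolated)
Conditions: N,N-diethylaniline, 190 °C, sealed tube
Reagents that add atoms: none
Why: Aromatic Claisen rearrangement ([3,3]-sigmatropic shift, then tautomerisation) can give only one ortho product because the two ortho positions are equivalent by symmetry and the para position carries chlorine.

Step 7
Reactants: 14 2-allyl-4-chloro-3,5-dimethoxyphenol
Product: 15 2-chloro-1,3-dimethoxy-5-(methoxymethoxy)-4-(prop-2-en-1-yl)benzene
Conditions: NaH, MOMCl, DMF, 0 °C to rt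
Reagents that add atoms: chloromethyl methyl ether (MOMCl), COCCl
Why: O-alkylation of the sodium phenoxide with the α-chloro ether (Williamson type) should protect the phenol as an acetal that is stable to the oxidative and basic steps that follow.

Step 8
Reactants: 15 2-chloro-1,3-dimethoxy-5-(methoxymethoxy)-4-(prop-2-en-1-yl)benzene
Product: 17 2-[3-chloro-2,4-dimethoxy-6-(methoxymethoxy)phenyl]acetaldehyde, via vicinal diol 16 (not isolated)
Conditions: OsO4 (2 mol%), NaIO4 (4 equiv), 2,6-lutidine, 1,4-dioxane/H2O (3:1), rt; used crude
Reagents that add atoms: sodium periodate, [Na+].[O-]I(=O)(=O)=O (terminal oxidant and oxygen source, relayed through catalytic osmium tetroxide, O=[Os](=O)(=O)=O)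
Why: Lemieux–Johnson oxidative cleavage (dihydroxylation of the terminal alkene, then periodate glycol cleavage) should give the arylacetaldehyde and is preferred over ozone, which could attack the electron-rich ring.

Step 9
Reactants: 17 2-[3-chloro-2,4-dimethoxy-6-(methoxymethoxy)phenyl]acetaldehyde
Product: 18 2-chloro-1,3-dimethoxy-5-(methoxymethoxy)-4-(prop-2-yn-1-yl)benzene
Conditions: dimethyl (1-diazo-2-oxopropyl)phosphonate, K2CO3, MeOH, 0 °C to rt
Reagents that add atoms: dimethyl (1-diazo-2-oxopropyl)phosphonate, CC(=O)C(=[N+]=[N-])P(=O)(OC)OC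
Why: Ohira–Bestmann (Seyferth–Gilbert) homologation, in which the methanolysed reagent adds to the aldehyde, eliminates phosphate and loses nitrogen with 1,2-hydrogen shift, should give the terminal alkyne under carbonate conditions mild enough for an enolisable aldehyde.

Step 10
Reactants: 2 1-iodo-2-(methoxymethoxy)-4-methylbenzene; 5 methyl 2,4,6-trimethylbenzoyl carbonate; 18 2-chloro-1,3-dimethoxy-5-(methoxymethoxy)-4-(prop-2-yn-1-yl)benzene
Product: 19 methyl 2-{3-[3-chloro-2,4-dimethoxy-6-(methoxymethoxy)phenyl]prop-1-yn-1-yl}-3-(methoxymethoxy)-5-methylbenzoate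
Conditions: Pd(OAc)2 (10 mol%), tri(2-furyl)phosphine (25 mol%), norbornene (1.5 equiv), Cs2CO3 (3 equiv), 5 (2.5 equiv), toluene, 100 °C, slow addition of 18
Reagents that add atoms: none
Why: Proposed new method: zerovalent palladium inserts into the C2–I bond of 2, norbornene carbopalladates the aryl palladium iodide, and carbonate-assisted metalation of the only free ortho C–H (C1) closes a five-membered aryl–norbornyl palladacycle of divalent palladium; oxidative addition of the carbonate C(=O)–O bond of 5 then gives a tetravalent palladium methoxycarbonyl species that reductively eliminates the C1–CO2Me bond. The aryl norbornyl palladium species now has both ortho positions filled and is too crowded to persist, so norbornene is expelled by β-carbon elimination and the C2–palladium species is intercepted by the cesium acetylide of 18 in a copper-free Sonogashira-type termination, with reductive elimination forming the C2–C(sp) bond and returning zerovalent palladium. The closest known reactions are the palladium/norbornene ortho-alkoxycarbonylation of aryl iodides with carboxylic–carbonic anhydrides (terminated by Heck coupling or by hydride) and palladium/norbornene ortho-functionalisation with ipso-alkynylation by terminal alkynes; their combination in one catalytic cycle is the untested element. No ring is closed in the product and no stereocentre is created. The step needs site selectivity (the C3 methoxymethoxy group occupies the second ortho position and, as the ortho substituent, favours norbornene insertion and later extrusion), transfer of the methoxycarbonyl and not the aroyl half of 5 (the two ortho methyl groups of the mesitoyl unit block that carbonyl), and the right order of events (norbornene insertion is faster than direct alkynylation, helped by slow addition of 18). Toluene, in which Cs2CO3 is sparingly soluble, is chosen to hold back base-induced propargyl-to-allenyl isomerisation of the skipped alkyne.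

Step 11
Reactants: 19 methyl 2-{3-[3-chloro-2,4-dimethoxy-6-(methoxymethoxy)phenyl]prop-1-yn-1-yl}-3-(methoxymethoxy)-5-methylbenzoate
Product: 20 methyl 2-{3-[3-chloro-2,4-dimethoxy-6-(methoxymethoxy)phenyl]-2-oxopropyl}-3-(methoxymethoxy)-5-methylbenzoate
Conditions: AuCl3 (5 mol%), 1,4-dioxane/H2O (4:1), rt
Reagents that add atoms: water, O
Why: In this gold-catalysed, neighbouring-group-assisted alkyne hydration the ester carbonyl oxygen should attack the gold-activated alkyne 6-endo-dig at the carbon remote from ring A, water adds at the former carbonyl carbon, and opening of the hemi-orthoester with protodeauration leaves the ketone on that remote carbon and restores the methyl ester.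

Step 12
Reactants: 20 methyl 2-{3-[3-chloro-2,4-dimethoxy-6-(methoxymethoxy)phenyl]-2-oxopropyl}-3-(methoxymethoxy)-5-methylbenzoate
Product: 21 methyl 2-[3-(3-chloro-6-hydroxy-2,4-dimethoxyphenyl)-2-oxopropyl]-3-hydroxy-5-methylbenzoate (target)
Conditions: HCl (2 M) in MeOH/H2O (9:1), 35 °C, short reaction time; NaHCO3 quench
Reagents that add atoms: none
Why: Acid-catalysed acetal exchange (MOM ether cleavage through the oxocarbenium ion) should pass both methoxymethyl groups to methanol, and the low temperature and methyl ester/methanol match are chosen to spare the ketone and ester.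

**Compound list**

1 | 2-iodo-5-methylphenol | Cc1ccc(I)c(O)c1 | starting material
2 | 1-iodo-2-(methoxymethoxy)-4-methylbenzene | COCOc1cc(C)ccc1I | intermediate
3 | 2,4,6-trimethylbenzoic acid | Cc1cc(C)c(C(=O)O)c(C)c1 | starting material
4 | methyl chloroformate | COC(=O)Cl | starting material
5 | methyl 2,4,6-trimethylbenzoyl carbonate | COC(=O)OC(=O)c1c(C)cc(C)cc1C | intermediate
6 | 1,3-dimethoxybenzene | COc1cccc(OC)c1 | starting material
7 | (2,6-dimethoxyphenyl)lithium | [Li]c1c(OC)cccc1OC | intermediate
8 | 2-chloro-1,3-dimethoxybenzene | COc1cccc(OC)c1Cl | intermediate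
9 | 2-(4-chloro-3,5-dimethoxyphenyl)-4,4,5,5-tetramethyl-1,3,2-dioxaborolane | COc1cc(B2OC(C)(C)C(C)(C)O2)cc(OC)c1Cl | intermediate
10 | 4-chloro-3,5-dimethoxyphenol | COc1cc(O)cc(OC)c1Cl | intermediate
11 | allyl bromide | C=CCBr | starting material
12 | 2-chloro-1,3-dimethoxy-5-(prop-2-en-1-yloxy)benzene | C=CCOc1cc(OC)c(Cl)c(OC)c1 | intermediate
13 | 6-allyl-4-chloro-3,5-dimethoxycyclohexa-2,4-dien-1-one (racemic) | C=CCC1C(=O)C=C(OC)C(Cl)=C1OC | intermediate
14 | 2-allyl-4-chloro-3,5-dimethoxyphenol | C=CCc1c(O)cc(OC)c(Cl)c1OC | intermediate
15 | 2-chloro-1,3-dimethoxy-5-(methoxymethoxy)-4-(prop-2-en-1-yl)benzene | C=CCc1c(OCOC)cc(OC)c(Cl)c1OC | intermediate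
16 | 3-[3-chloro-2,4-dimethoxy-6-(methoxymethoxy)phenyl]propane-1,2-diol (racemic) | OCC(O)Cc1c(OCOC)cc(OC)c(Cl)c1OC | intermediate
17 | 2-[3-chloro-2,4-dimethoxy-6-(methoxymethoxy)phenyl]acetaldehyde | O=CCc1c(OCOC)cc(OC)c(Cl)c1OC | intermediate
18 | 2-chloro-1,3-dimethoxy-5-(methoxymethoxy)-4-(prop-2-yn-1-yl)benzene | C#CCc1c(OCOC)cc(OC)c(Cl)c1OC | intermediate
19 | methyl 2-{3-[3-chloro-2,4-dimethoxy-6-(methoxymethoxy)phenyl]prop-1-yn-1-yl}-3-(methoxymethoxy)-5-methylbenzoate | COC(=O)c1cc(C)cc(OCOC)c1C#CCc1c(OCOC)cc(OC)c(Cl)c1OC | intermediate
20 | methyl 2-{3-[3-chloro-2,4-dimethoxy-6-(methoxymethoxy)phenyl]-2-oxopropyl}-3-(methoxymethoxy)-5-methylbenzoate | COC(=O)c1cc(C)cc(OCOC)c1CC(=O)Cc1c(OCOC)cc(OC)c(Cl)c1OC | intermediate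
21 | methyl 2-[3-(3-chloro-6-hydroxy-2,4-dimethoxyphenyl)-2-oxopropyl]-3-hydroxy-5-methylbenzoate | COC(=O)c1cc(C)cc(O)c1CC(=O)Cc1c(O)cc(OC)c(Cl)c1OC | target

**Summary**

Total step count: 12. Longest linear sequence: 10 steps (steps 3 to 12, from 1,3-dimethoxybenzene 6 to target 21).

**Steps most likely to fail**

1. Step 10 (proposed new method). The acetylide may capture the aryl palladium iodide before norbornene insertion, giving alkynylation without ester transfer. The anhydride may decarboxylate at 100 °C, and the base may isomerise the skipped alkyne to an allene before or after coupling. The fallback makes the same two bonds one after the other by known reactions; it sets out from alkyne 18 and returns at 19. Purchased methyl 3-hydroxy-5-methylbenzoate would be protected (NaH, MOMCl, DMF) to methyl 3-(methoxymethoxy)-5-methylbenzoate F1. Directed magnesiation with TMPMgCl·LiCl in THF at 0 °C at C2, the position flanked by the ester and the acetal oxygen, would give [2-(methoxycarbonyl)-6-(methoxymethoxy)-4-methylphenyl]magnesium chloride F2, which iodine would convert to methyl 2-iodo-3-(methoxymethoxy)-5-methylbenzoate F3. Sonogashira coupling of F3 with 18 (PdCl2(PPh3)2, CuI, Et3N, THF, 40 °C) would then give 19.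

2. Step 11. The methoxymethyl ether oxygen at C3 of ring A may attack the gold-activated alkyne (5-endo) in competition with the ester carbonyl, which would lead to benzofuran formation with loss or migration of the acetal group. The hemi-orthoester may also collapse with loss of methanol and lactonise, and acid released from the gold salt may cleave a MOM ether early. The fallback avoids π-acid activation; it sets out from 19 and returns at 20. Copper-catalysed protoboration (CuCl, Xantphos, NaOtBu in catalytic amount, B2pin2, MeOH, THF, rt) should place boron on the alkyne carbon remote from ring A and hydrogen on the carbon attached to ring A. This would give methyl 2-[(1Z)-3-[3-chloro-2,4-dimethoxy-6-(methoxymethoxy)phenyl]-2-(4,4,5,5-tetramethyl-1,3,2-dioxaborolan-2-yl)prop-1-en-1-yl]-3-(methoxymethoxy)-5-methylbenzoate F4. Oxidation of the C–B bond with NaBO3·4H2O in THF/H2O at rt would give the enol and hence ketone 20.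

3. Step 12. Under the acid needed to cleave two aryl MOM ethers, either freed o-hydroxybenzyl ketone unit may close to a hemiketal and dehydrate to a benzofuran. The keto ester may also lactonise, and released formaldehyde equivalents may alkylate the electron-rich ring B. The fallback moves the acid step to the alkyne stage and ends with a fluoride deprotection; it sets out from 19 and returns at 21. Treatment of 19 with HCl in MeOH would give methyl 2-[3-(3-chloro-6-hydroxy-2,4-dimethoxyphenyl)prop-1-yn-1-yl]-3-hydroxy-5-methylbenzoate F5, which is stable to acid in the absence of a π-acidic metal. Silylation (TIPSOTf, 2,6-lutidine, CH2Cl2, 0 °C) would give the bis(triisopropylsilyl) ether F6, whose bulky and weakly nucleophilic silyl ether oxygens should not compete with the ester. The ester-assisted hydration of step 11 (AuCl3, 1,4-dioxane/H2O, rt) would give the bis(triisopropylsilyl) keto ester F7. Buffered fluoride (Bu4NF/AcOH, THF, 0 °C) would then free both phenols to give 21 without strong acid or base.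

**Further compounds**

F1 | step 10 | methyl 3-(methoxymethoxy)-5-methylbenzoate | COCOc1cc(C)cc(C(=O)OC)c1
F2 | step 10 | [2-(methoxycarbonyl)-6-(methoxymethoxy)-4-methylphenyl]magnesium chloride | COCOc1cc(C)cc(C(=O)OC)c1[Mg]Cl
F3 | step 10 | methyl 2-iodo-3-(methoxymethoxy)-5-methylbenzoate | COCOc1cc(C)cc(C(=O)OC)c1I
F4 | step 11 | methyl 2-[(1Z)-3-[3-chloro-2,4-dimethoxy-6-(methoxymethoxy)phenyl]-2-(4,4,5,5-tetramethyl-1,3,2-dioxaborolan-2-yl)prop-1-en-1-yl]-3-(methoxymethoxy)-5-methylbenzoate | COC(=O)c1cc(C)cc(OCOC)c1/C=C(\Cc1c(OCOC)cc(OC)c(Cl)c1OC)B1OC(C)(C)C(C)(C)O1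
F5 | step 12 | methyl 2-[3-(3-chloro-6-hydroxy-2,4-dimethoxyphenyl)prop-1-yn-1-yl]-3-hydroxy-5-methylbenzoate | COC(=O)c1cc(C)cc(O)c1C#CCc1c(O)cc(OC)c(Cl)c1OC
F6 | step 12 | methyl 2-{3-[3-chloro-2,4-dimethoxy-6-(triisopropylsilyloxy)phenyl]prop-1-yn-1-yl}-5-methyl-3-(triisopropylsilyloxy)benzoate | COC(=O)c1cc(C)cc(O[Si](C(C)C)(C(C)C)C(C)C)c1C#CCc1c(O[Si](C(C)C)(C(C)C)C(C)C)cc(OC)c(Cl)c1OC
F7 | step 12 | methyl 2-{3-[3-chloro-2,4-dimethoxy-6-(triisopropylsilyloxy)phenyl]-2-oxopropyl}-5-methyl-3-(triisopropylsilyloxy)benzoate | COC(=O)c1cc(C)cc(O[Si](C(C)C)(C(C)C)C(C)C)c1CC(=O)Cc1c(O[Si](C(C)C)(C(C)C)C(C)C)cc(OC)c(Cl)c1OC
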